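**Plan**
1. Enabling feature: remove C8a' from either guaiazulen-3-yl unit and rejoin C3a' to C8'. The seven-membered ring (C3a', C4'-Me, C5', C6', C7'-iPr, C8') then collapses to the benzene ring of p-cymene, substituted ortho to its methyl group. Both azulenes can therefore be grown from 5-isopropyl-2-methylphenyl (carvacryl) rings.
2. Cuts, in order: both C1'–CH3 bonds (back to C1'–O); C8a'–C3a' and C8a'–C8' in both units (double Buchner reaction) to a bis(diazoketone); C8a'–C1' (diazomethane); C2–C3' and C6–C3' (double Suzuki–Miyaura coupling). This leaves a 2-bromo-6-chloroindenone and a β-boryl acrylate made from carvacrol and ethyl propiolate.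
3. Forward ring order: the benzo ring is bought. The five-membered ring of the core is closed by Friedel–Crafts acylation and dehydrogenated later. Both arms are then attached, and all four azulene rings (two five-membered, two seven-membered) arise in one operation.
4. Stereochemistry: the target has no stereocentre. The only element that matters is the geometry of the two arm alkenes (aryl cis to acyl), set by syn-borylcupration in step 3 and kept by stereoretentive steps.

Key step: step 15

Numbering: unprimed locants are those of inden-1-one. Primed locants follow guaiazulene (C1'-Me, C3' bonded to the core, C4'-Me, C7'-iPr).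
Assumption: rotation about C2–C3' and C6–C3' is taken not to give separable atropisomers, since the target structure carries no stereodescriptor. Compounds 10–18 are racemic at C3, a centre that becomes sp2 in step 10.

**Step 1**
Reactants: 1 carvacrol (5-isopropyl-2-methylphenol)
Product: 2 5-isopropyl-2-methylphenyl trifluoromethanesulfonate
Conditions: Tf2O, pyridine, CH2Cl2, 0 °C
Reagents that add atoms: trifluoromethanesulfonic anhydride, O=S(=O)(OS(=O)(=O)C(F)(F)F)C(F)(F)F
Why: Standard O-triflation of a phenol turns the C–O bond of carvacrol into a cross-coupling handle without touching the alkyl groups.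

**Step 2**
Reactants: 2 5-isopropyl-2-methylphenyl trifluoromethanesulfonate; 3 ethyl propiolate
Product: 6 ethyl 3-(5-isopropyl-2-methylphenyl)prop-2-ynoate, via lithium acetylide 4 (not isolated), via alkynylzinc bromide 5 (not isolated)
Conditions: 3, LiN(iPr)2, THF, −78 °C; ZnBr2, −78 to 0 °C; then 2, PdCl2(dppf) (5 mol %), THF, 55 °C
Reagents that add atoms: none
Why: Negishi alkynylation with a preformed zinc acetylide avoids the amine-induced Michael addition and oligomerisation that trouble Sonogashira couplings of propiolates, and dppf-ligated palladium inserts into ortho-substituted aryl triflates.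

**Step 3**
Reactants: 6 ethyl 3-(5-isopropyl-2-methylphenyl)prop-2-ynoate
Product: 7 ethyl (Z)-3-(5-isopropyl-2-methylphenyl)-3-(4,4,5,5-tetramethyl-1,3,2-dioxaborolan-2-yl)prop-2-enoate (aryl cis to ester; boron trans)
Conditions: B2pin2 (1.1 equiv), CuCl (5 mol %), Xantphos (5 mol %), NaOtBu (10 mol %), MeOH (2 equiv), THF, rt
Reagents that add atoms: bis(pinacolato)diboron, CC1(C)OB(OC1(C)C)B1OC(C)(C)C(C)(C)O1
Why: Copper-catalysed conjugate borylation (syn-borylcupration, then stereoretentive protonation by MeOH) places boron on the β-carbon with boron and hydrogen on the same side, so the aryl ring ends up cis to the ester as the key step requires.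

**Step 4**
Reactants: 8 (4-chloro-3-methylphenyl)boronic acid; 9 ethyl (E)-but-2-enoate
Product: 11 rac-3-(4-chloro-3-methylphenyl)butanoic acid, via ethyl ester 10 (not isolated)
Conditions: [Rh(cod)OH]2 (1.5 mol %), dioxane/H2O 6:1, 50 °C; then aq NaOH, MeOH, 50 °C; HCl work-up
Reagents that add atoms: sodium hydroxide, [Na+].[OH-]
Why: Hayashi–Miyaura rhodium-catalysed 1,4-addition of an arylboronic acid to a crotonate, followed by saponification in the same flask; the new C3 centre is deliberately racemic because it is erased in step 10.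

**Step 5**
Reactants: 11 rac-3-(4-chloro-3-methylphenyl)butanoic acid
Product: 12 rac-3-(2-bromo-4-chloro-5-methylphenyl)butanoic acid
Conditions: Br2 (1.05 equiv), FeBr3 (5 mol %), CH2Cl2, 0 °C, dark
Reagents that add atoms: bromine, BrBr
Why: Electrophilic aromatic bromination should go to the one position that is para to the methyl group and ortho to the sec-alkyl chain, since the alternatives are either flanked on both sides or activated only by chlorine.

**Step 6**
Reactants: 12 rac-3-(2-bromo-4-chloro-5-methylphenyl)butanoic acid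
Product: 14 rac-4-bromo-6-chloro-3,7-dimethylindan-1-one, via acid chloride 13 (not isolated)
Conditions: (COCl)2, DMF (cat.), CH2Cl2, rt; then AlCl3 (1.3 equiv), CH2Cl2, 0 °C to rt
Reagents that add atoms: none
Why: Intramolecular Friedel–Crafts acylation closes the five-membered ring of the core onto the only free ortho position, next to the methyl group, because bromine blocks the other one.

**Step 7**
Reactants: 14 rac-4-bromo-6-chloro-3,7-dimethylindan-1-one; 15 isopropenylboronic acid pinacol ester
Product: 16 rac-6-chloro-3,7-dimethyl-4-(prop-1-en-2-yl)indan-1-one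
Conditions: PdCl2(dppf) (3 mol %), K2CO3, dioxane/H2O 5:1, 80 °C
Reagents that add atoms: none
Why: Suzuki–Miyaura coupling in which zerovalent palladium bearing dppf inserts into the C4–Br bond and leaves the C6–Cl bond for step 12.

**Step 8**
Reactants: 16 rac-6-chloro-3,7-dimethyl-4-(prop-1-en-2-yl)indan-1-one
Product: 17 rac-6-chloro-4-(2-hydroxypropan-2-yl)-3,7-dimethylindan-1-one
Conditions: Co(acac)2 (10 mol %), PhSiH3 (2 equiv), O2 (1 atm), THF, rt
Reagents that add atoms: dioxygen, O=O
Why: Mukaiyama hydration, in which hydrogen-atom transfer from a cobalt hydride gives the tertiary benzylic radical that O2 traps and the silane reduces to the Markovnikov alcohol, under neutral conditions that spare the ketone and the aryl chloride.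

**Step 9**
Reactants: 17 rac-6-chloro-4-(2-hydroxypropan-2-yl)-3,7-dimethylindan-1-one
Product: 18 rac-C1-O-triethylsilyl enol ether (C1=C2) of 6-chloro-3,7-dimethyl-4-[2-(triethylsilyloxy)propan-2-yl]indan-1-one
Conditions: TESOTf (2.6 equiv), Et3N (4 equiv), CH2Cl2, 0 °C to rt
Reagents that add atoms: triethylsilyl trifluoromethanesulfonate, CC[Si](CC)(CC)OS(=O)(=O)C(F)(F)F
Why: A silyl triflate with a tertiary amine silylates the hindered tertiary alcohol and, by soft enolisation, converts the ketone into its only possible silyl enol ether, so protection and activation cost one step.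

**Step 10**
Reactants: 18 bis-silylated indanone derivative
Product: 19 6-chloro-3,7-dimethyl-4-[2-(triethylsilyloxy)propan-2-yl]inden-1-one
Conditions: Pd(OAc)2 (1.05 equiv), MeCN, rt, dark
Reagents that add atoms: none
Why: Saegusa–Ito oxidation, in which divalent palladium binds C2 on the face opposite the C3 methyl group and hence syn to C3–H, so β-hydride elimination to the indenone is geometrically easy and the tertiary silyl ether is untouched.

**Step 11**
Reactants: 19 6-chloro-3,7-dimethyl-4-[2-(triethylsilyloxy)propan-2-yl]inden-1-one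
Product: 21 2-bromo-6-chloro-3,7-dimethyl-4-[2-(triethylsilyloxy)propan-2-yl]inden-1-one, via trans-2,3-dibromide 20 (not isolated)
Conditions: Br2 (1.05 equiv), CH2Cl2, 0 °C; then Et3N (3 equiv), 0 °C to rt
Reagents that add atoms: bromine, BrBr
Why: Classical α-bromination of a β-methyl cyclic enone by bromine addition and amine-induced E1cB loss of HBr through the acidic C2–H; the amine also keeps the medium non-acidic for the silyl ether.

**Step 12**
Reactants: 21 2-bromo-6-chloro-3,7-dimethyl-4-[2-(triethylsilyloxy)propan-2-yl]inden-1-one; 7 (Z)-β-boryl acrylate (2.6 equiv)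
Product: 22 diethyl (2E,2'E)-3,3'-{3,7-dimethyl-1-oxo-4-[2-(triethylsilyloxy)propan-2-yl]-1H-indene-2,6-diyl}bis[3-(5-isopropyl-2-methylphenyl)prop-2-enoate] (each aryl cis to its ester)
Conditions: Pd(OAc)2 (8 mol %), SPhos (16 mol %), K3PO4 (5 equiv), toluene/H2O 10:1, 90 °C, dark
Reagents that add atoms: none
Why: Two-fold Suzuki–Miyaura coupling with retention of alkene geometry, since α-bromoenones are excellent electrophiles and the SPhos-ligated catalyst also activates the ortho-methyl aryl chloride, which places the core trans and each carvacryl ring cis to its ester.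

**Step 13**
Reactants: 22 bis(ethyl ester)
Product: 23 (2E,2'E)-3,3'-{3,7-dimethyl-1-oxo-4-[2-(triethylsilyloxy)propan-2-yl]-1H-indene-2,6-diyl}bis[3-(5-isopropyl-2-methylphenyl)prop-2-enoic acid]
Conditions: LiOH (6 equiv), THF/MeOH/H2O 3:1:1, rt to 40 °C; cold dilute HCl to pH 4
Reagents that add atoms: lithium hydroxide, [Li+].[OH-]
Why: Ordinary ester saponification, which the tetrasubstituted indenone alkene, the tertiary silyl ether and the trisubstituted acrylate geometry should tolerate at or near room temperature.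

**Step 14**
Reactants: 23 bis(acrylic acid)
Product: 25 2,6-bis[(1E)-4-diazo-1-(5-isopropyl-2-methylphenyl)-3-oxobut-1-en-1-yl]-3,7-dimethyl-4-[2-(triethylsilyloxy)propan-2-yl]inden-1-one, via bis(acid chloride) 24 (not isolated)
Conditions: 1-chloro-N,N,2-trimethylprop-1-en-1-amine (2.4 equiv), CH2Cl2, 0 °C; then added to CH2N2 (ca. 8 equiv), Et2O, 0 °C
Reagents that add atoms: diazomethane, C=[N+]=[N-]
Why: Acylation of diazomethane (first stage of the Arndt–Eistert sequence) after neutral acid chloride formation with an α-chloroenamine that liberates no HCl; the β,β-disubstitution of both enoyl units and the tetrasubstituted indenone alkene should suppress dipolar cycloaddition of diazomethane.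

**Step 15**
Reactants: 25 bis(diazoketone)
Product: 28 2,6-bis[7-isopropyl-4-methyl-1-(trifluoromethylsulfonyloxy)azulen-3-yl]-3,7-dimethyl-4-[2-(triethylsilyloxy)propan-2-yl]inden-1-one, via bis(8aH-azulen-1-one) 26 (not isolated), via bis(1-hydroxyazulene) 27 (not isolated)
Conditions: Rh2(O2CCMe3)4 (2 mol %), CH2Cl2, rt, 25 added over 4 h (final ca. 2 mM), argon; then DMAP (6 equiv), PhNTf2 (3 equiv), rt
Reagents that add atoms: N-phenylbis(trifluoromethanesulfonimide), O=S(=O)(N(c1ccccc1)S(=O)(=O)C(F)(F)F)C(F)(F)F
Why: Proposed new method: loss of N2 from each diazoketone at divalent rhodium gives an electrophilic keto-carbenoid whose carbon (future C8a') adds across the ipso–ortho bond C1–C6 of the cymene ring held cis to it, forming C8a'–C3a' and C8a'–C8' in one [2+1] event. Each five-membered ring (C8a', C1', C2', C3', C3a') is thus closed by intramolecular cyclopropanation, and each seven-membered ring arises from the norcaradiene by disrotatory six-electron electrocyclic opening of the old C3a'–C8' bond, that is by ring expansion and not by cyclisation. DMAP then removes the doubly activated C8a'–H of 26, so the only new stereocentres (C8a' and, transiently, C3a' and C8') need no control and are erased on aromatisation to 27, which is too air-sensitive to isolate and is sulfonylated in the same flask. The closest known reaction type is the rhodium-carboxylate-catalysed intramolecular Buchner reaction of 1-diazo-4-arylbutan-2-ones, including its 4-halo variant that loses HX to give 1-hydroxyazulenes trapped as esters or triflates; an already unsaturated tether, a fully substituted C3' and two such events in one molecule have not been shown. Chemoselectivity rests on the E geometry of both alkenes, which holds the electron-poor indenone core trans to the carbenoid and out of reach, and on the silyl ether, which removes O–H insertion. Regioselectivity (C1–C6 and not C1–C2) rests on the ortho methyl group, which twists the ring perpendicular to the enone plane as the cyclopropanation requires and shields its own side.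

**Step 16**
Reactants: 28 bis(azulenyl triflate)
Product: 29 2,6-bis(7-isopropyl-1,4-dimethylazulen-3-yl)-3,7-dimethyl-4-[2-(triethylsilyloxy)propan-2-yl]inden-1-one
Conditions: trimethylboroxine (2 equiv), Pd(OAc)2 (10 mol %), SPhos (20 mol %), K3PO4 (4 equiv), dioxane/H2O 20:1, 80 °C
Reagents that add atoms: trimethylboroxine, CB1OB(C)OB(C)O1
Why: Suzuki–Miyaura methylation, for which 1-azulenyl triflates are established partners with electron-rich biarylphosphine ligands, while the ketone and the silyl ether are inert to the boron reagent.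

**Step 17**
Reactants: 29 silyl-protected target
Product: 30 2,6-bis(7-isopropyl-1,4-dimethylazulen-3-yl)-4-(2-hydroxypropan-2-yl)-3,7-dimethylinden-1-one (CNP0151235.0)
Conditions: TBAF (2 equiv), AcOH (2 equiv), THF, rt to 40 °C
Reagents that add atoms: none
Why: Fluoride-induced Si–O cleavage, buffered with AcOH so that neither the acid-sensitive azulenes and tertiary benzylic alcohol nor the base-sensitive C3 methyl group of the indenone meets an extreme of pH.

**Compound list**
1 | carvacrol | Cc1ccc(C(C)C)cc1O | starting material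
2 | 5-isopropyl-2-methylphenyl trifluoromethanesulfonate | Cc1ccc(C(C)C)cc1OS(=O)(=O)C(F)(F)F | intermediate
3 | ethyl propiolate | C#CC(=O)OCC | starting material
4 | ethyl 3-lithioprop-2-ynoate | [Li]C#CC(=O)OCC | intermediate
5 | (3-ethoxy-3-oxoprop-1-yn-1-yl)zinc bromide | Br[Zn]C#CC(=O)OCC | intermediate
6 | ethyl 3-(5-isopropyl-2-methylphenyl)prop-2-ynoate | CCOC(=O)C#Cc1cc(C(C)C)ccc1C | intermediate
7 | ethyl (Z)-3-(5-isopropyl-2-methylphenyl)-3-(pinacolatoboryl)prop-2-enoate | CCOC(=O)/C=C(/B1OC(C)(C)C(C)(C)O1)c1cc(C(C)C)ccc1C | intermediate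
8 | (4-chloro-3-methylphenyl)boronic acid | Cc1cc(B(O)O)ccc1Cl | starting material
9 | ethyl (E)-but-2-enoate | C/C=C/C(=O)OCC | starting material
10 | rac-ethyl 3-(4-chloro-3-methylphenyl)butanoate | CCOC(=O)CC(C)c1ccc(Cl)c(C)c1 | intermediate
11 | rac-3-(4-chloro-3-methylphenyl)butanoic acid | OC(=O)CC(C)c1ccc(Cl)c(C)c1 | intermediate
12 | rac-3-(2-bromo-4-chloro-5-methylphenyl)butanoic acid | OC(=O)CC(C)c1cc(C)c(Cl)cc1Br | intermediate
13 | rac-3-(2-bromo-4-chloro-5-methylphenyl)butanoyl chloride | ClC(=O)CC(C)c1cc(C)c(Cl)cc1Br | intermediate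
14 | rac-4-bromo-6-chloro-3,7-dimethylindan-1-one | CC1CC(=O)c2c(C)c(Cl)cc(Br)c21 | intermediate
15 | isopropenylboronic acid pinacol ester | C=C(C)B1OC(C)(C)C(C)(C)O1 | starting material
16 | rac-6-chloro-3,7-dimethyl-4-(prop-1-en-2-yl)indan-1-one | CC1CC(=O)c2c(C)c(Cl)cc(C(C)=C)c21 | intermediate
17 | rac-6-chloro-4-(2-hydroxypropan-2-yl)-3,7-dimethylindan-1-one | CC1CC(=O)c2c(C)c(Cl)cc(C(C)(C)O)c21 | intermediate
18 | rac-C1-O-triethylsilyl enol ether of 6-chloro-3,7-dimethyl-4-[2-(triethylsilyloxy)propan-2-yl]indan-1-one | CC1C=C(O[Si](CC)(CC)CC)c2c(C)c(Cl)cc(C(C)(C)O[Si](CC)(CC)CC)c21 | intermediate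
19 | 6-chloro-3,7-dimethyl-4-[2-(triethylsilyloxy)propan-2-yl]inden-1-one | CC1=CC(=O)c2c(C)c(Cl)cc(C(C)(C)O[Si](CC)(CC)CC)c21 | intermediate
20 | rac-trans-2,3-dibromo-6-chloro-3,7-dimethyl-4-[2-(triethylsilyloxy)propan-2-yl]indan-1-one (one enantiomer drawn) | C[C@]1(Br)[C@H](Br)C(=O)c2c(C)c(Cl)cc(C(C)(C)O[Si](CC)(CC)CC)c21 | intermediate
21 | 2-bromo-6-chloro-3,7-dimethyl-4-[2-(triethylsilyloxy)propan-2-yl]inden-1-one | CC1=C(Br)C(=O)c2c(C)c(Cl)cc(C(C)(C)O[Si](CC)(CC)CC)c21 | intermediate
22 | (E,E)-bis(ethyl 3-arylacrylate) of the core, aryl cis to ester | CC1=C(/C(c2cc(C(C)C)ccc2C)=C/C(=O)OCC)C(=O)c2c(C)c(/C(c3cc(C(C)C)ccc3C)=C/C(=O)OCC)cc(C(C)(C)O[Si](CC)(CC)CC)c21 | intermediate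
23 | (E,E)-bis(3-arylacrylic acid) of the core | CC1=C(/C(c2cc(C(C)C)ccc2C)=C/C(=O)O)C(=O)c2c(C)c(/C(c3cc(C(C)C)ccc3C)=C/C(=O)O)cc(C(C)(C)O[Si](CC)(CC)CC)c21 | intermediate
24 | (E,E)-bis(3-arylacryloyl chloride) of the core | CC1=C(/C(c2cc(C(C)C)ccc2C)=C/C(=O)Cl)C(=O)c2c(C)c(/C(c3cc(C(C)C)ccc3C)=C/C(=O)Cl)cc(C(C)(C)O[Si](CC)(CC)CC)c21 | intermediate
25 | 2,6-bis[(1E)-4-diazo-1-(5-isopropyl-2-methylphenyl)-3-oxobut-1-en-1-yl]-3,7-dimethyl-4-[2-(triethylsilyloxy)propan-2-yl]inden-1-one | CC1=C(/C(c2cc(C(C)C)ccc2C)=C/C(=O)C=[N+]=[N-])C(=O)c2c(C)c(/C(c3cc(C(C)C)ccc3C)=C/C(=O)C=[N+]=[N-])cc(C(C)(C)O[Si](CC)(CC)CC)c21 | intermediate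
26 | 2,6-bis(7-isopropyl-4-methyl-1-oxo-1,8a-dihydroazulen-3-yl)-3,7-dimethyl-4-[2-(triethylsilyloxy)propan-2-yl]inden-1-one (mixture of C8a' epimers) | CC1=C(C2=CC(=O)C3C=C(C(C)C)C=CC(C)=C23)C(=O)c2c(C)c(C3=CC(=O)C4C=C(C(C)C)C=CC(C)=C34)cc(C(C)(C)O[Si](CC)(CC)CC)c21 | intermediate
27 | 2,6-bis(1-hydroxy-7-isopropyl-4-methylazulen-3-yl)-3,7-dimethyl-4-[2-(triethylsilyloxy)propan-2-yl]inden-1-one | CC1=C(c2cc(O)c3cc(C(C)C)ccc(C)c2-3)C(=O)c2c(C)c(-c3cc(O)c4cc(C(C)C)ccc(C)c3-4)cc(C(C)(C)O[Si](CC)(CC)CC)c21 | intermediate
28 | 2,6-bis[7-isopropyl-4-methyl-1-(trifluoromethylsulfonyloxy)azulen-3-yl]-3,7-dimethyl-4-[2-(triethylsilyloxy)propan-2-yl]inden-1-one | CC1=C(c2cc(OS(=O)(=O)C(F)(F)F)c3cc(C(C)C)ccc(C)c2-3)C(=O)c2c(C)c(-c3cc(OS(=O)(=O)C(F)(F)F)c4cc(C(C)C)ccc(C)c3-4)cc(C(C)(C)O[Si](CC)(CC)CC)c21 | intermediate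
29 | 2,6-bis(7-isopropyl-1,4-dimethylazulen-3-yl)-3,7-dimethyl-4-[2-(triethylsilyloxy)propan-2-yl]inden-1-one | CC1=C(c2cc(C)c3cc(C(C)C)ccc(C)c2-3)C(=O)c2c(C)c(-c3cc(C)c4cc(C(C)C)ccc(C)c3-4)cc(C(C)(C)O[Si](CC)(CC)CC)c21 | intermediate
30 | 2,6-bis(7-isopropyl-1,4-dimethylazulen-3-yl)-4-(2-hydroxypropan-2-yl)-3,7-dimethylinden-1-one | CC1=C(c2cc(C)c3cc(C(C)C)ccc(C)c2-3)C(=O)c2c(C)c(-c3cc(C)c4cc(C(C)C)ccc(C)c3-4)cc(C(C)(C)O)c21 | target

**Step count**
Total: 17 steps. Longest linear sequence: 14 steps (steps 4–17, from 8 and 9). The arm fragment 7 takes 3 steps (steps 1–3) and enters twice in step 12.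

**Steps most likely to fail**

1. Step 15 (key step).
- What may go wrong:
  - the carbenoid may attack C6 of the cymene ring end-on, a formal aromatic substitution that closes a six-membered ring;
  - it may add on the methyl-bearing side;
  - it may undergo Wolff rearrangement;
  - the two carbenoid sites may couple between molecules;
  - the hydroxyazulenes may oxidise before they are trapped.
- Fallback with known chemistry, in which the azulene rings are bought instead of built. It sets out from 21. Commercial guaiazulene F1 is brominated at its nucleophilic C3 (NBS, hexane, 0 °C) to 3-bromoguaiazulene F2. This is used at once in a Miyaura borylation (B2pin2, PdCl2(dppf), KOAc, dioxane, 80 °C) to give guaiazulen-3-ylboronic acid pinacol ester F3. Two-fold Suzuki–Miyaura coupling of F3 with 21 under the conditions of step 12 comes back to the route at 29.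

2. Step 12.
- What may go wrong:
  - oxidative addition at the hindered C6–Cl bond may be slow;
  - the electron-poor, α-branched alkenylboronate may protodeboronate in hot aqueous base;
  - prolonged heating with base may erode the alkene geometry.
- Fallback that forms the same bonds by C–H alkenylation. It sets out from 2 and 21. A Mizoroki–Heck reaction of 2 with ethyl acrylate (Pd(OAc)2, dppp, Et3N, DMF, 90 °C) gives ethyl (E)-3-(5-isopropyl-2-methylphenyl)prop-2-enoate F4. A two-fold Heck reaction of 21 with F4 (Pd2(dba)3, P(tBu)3, Cy2NMe, dioxane, 100 °C) then proceeds by syn-carbopalladation, bond rotation and syn β-hydride elimination. That sequence places the incoming core trans and the resident aryl ring cis to the ester. The fallback comes back to the route at 22.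

3. Step 14.
- What may go wrong:
  - diazomethane may add as a dipole to one of the conjugated alkenes;
  - the acid chloride may lose its alkene geometry or cyclise onto the cis aryl ring;
  - incomplete reaction at one of the two sites would give mixtures.
- Fallback that avoids diazomethane. It sets out from 23, by way of 24. Palladium-catalysed acylation of MeZnCl (Pd(PPh3)4, THF, 0 °C) gives the bis(methyl ketone) F5. Kinetic deprotonation (LiN(SiMe3)2, THF, −78 °C) and trifluoroacetylation with CF3CO2CH2CF3 give the bis(trifluoroacetyl ketone) F6. Detrifluoroacetylative diazo transfer (MsN3, Et3N, H2O, MeCN, rt), the standard entry to α'-diazo enones, comes back to the route at 25.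

**Further compounds**
F1 | step 15 | guaiazulene (7-isopropyl-1,4-dimethylazulene, purchased) | c1cc(C)c2cc(C(C)C)ccc(C)c1-2
F2 | step 15 | 3-bromoguaiazulene | Brc1cc(C)c2cc(C(C)C)ccc(C)c1-2
F3 | step 15 | guaiazulen-3-ylboronic acid pinacol ester | CC1(C)OB(OC1(C)C)c1cc(C)c2cc(C(C)C)ccc(C)c1-2
F4 | step 12 | ethyl (E)-3-(5-isopropyl-2-methylphenyl)prop-2-enoate | CCOC(=O)/C=C/c1cc(C(C)C)ccc1C
F5 | step 14 | 2,6-bis[(1E)-1-(5-isopropyl-2-methylphenyl)-3-oxobut-1-en-1-yl]-3,7-dimethyl-4-[2-(triethylsilyloxy)propan-2-yl]inden-1-one | CC1=C(/C(c2cc(C(C)C)ccc2C)=C/C(C)=O)C(=O)c2c(C)c(/C(c3cc(C(C)C)ccc3C)=C/C(C)=O)cc(C(C)(C)O[Si](CC)(CC)CC)c21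
F6 | step 14 | 2,6-bis[(1E)-6,6,6-trifluoro-1-(5-isopropyl-2-methylphenyl)-3,5-dioxohex-1-en-1-yl]-3,7-dimethyl-4-[2-(triethylsilyloxy)propan-2-yl]inden-1-one | CC1=C(/C(c2cc(C(C)C)ccc2C)=C/C(=O)CC(=O)C(F)(F)F)C(=O)c2c(C)c(/C(c3cc(C(C)C)ccc3C)=C/C(=O)CC(=O)C(F)(F)F)cc(C(C)(C)O[Si](CC)(CC)CC)c21
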